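**Plan**

1. The retrosynthesis first removes the five O-benzyl groups and cuts the two aryl–C(=O) bonds of the terminal rings (late Friedel–Crafts acylation).
2. Ring B is then cut across two ring bonds, C(bridge-bearing)–C(OBn) and C(OH)–C(acyl). Its three C–O carbons alternate with two bridge-bearing carbons and one acyl-bearing carbon, so a 2,4-bis(arylmethyl)-1-methoxy-1,3-bis(silyloxy)diene (four carbons, both terminal rings) and a 1-benzyloxy ynone (two carbons, the isovaleryl group) supply all six ring atoms.
3. The diene is traced to the Claisen self-condensation dimer of a 3-arylpropanoate, made from 2,4,6-trihydroxytoluene by formylation, O-methylation, O-benzylation, olefination and conjugate reduction. The ynone comes from benzyl alcohol, trichloroethylene and isovaleryl chloride.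
4. Forward order: terminal-ring unit (steps 1–5), chain carrying both units (step 6), diene (steps 7–8), ynone (steps 9–11), ring B (step 12), terminal acyl groups and deprotection (steps 13–16).
5. The target has no stereocentre. The only stereochemical element of the route is the (3Z) enol ether of the diene, set by allylic 1,3-strain in the kinetic deprotonation.

Key step: step 12

Abbreviations: Ar = 2,6-bis(benzyloxy)-4-methoxy-3-methylphenyl; Ar' = 2,6-bis(benzyloxy)-4-methoxy-3-methyl-5-(3-methylbutanoyl)phenyl.

Remark: the geometry of the enol ether in 10 and of the ketene acetal bond C1=C2 in 11 and 12 is assumed to be uncontrolled, which is without consequence because both bonds end inside aromatic ring B; 9 is racemic and its stereocentre disappears in step 7; compounds 1, 6, 13, 14, 17 and 26 are taken as commercial.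

**Route**

Step 1
Reactants: 1 2,4,6-trihydroxytoluene
Product: 3 2,4,6-trihydroxy-3-methylbenzaldehyde, via iminium chloride 2 (not isolated)
Conditions: POCl3 (1.1 equiv), DMF (1.2 equiv), EtOAc, 0 °C to rt; then H2O, 50 °C
Reagents that add atoms: N,N-dimethylformamide CN(C)C=O; water O
Why: Vilsmeier–Haack formylation, in which the chloroiminium ion attacks one of the two equivalent free carbons of the very electron-rich triol and hydrolysis of iminium salt 2 gives the aldehyde, whose carbonyl group deactivates the ring against a second formylation.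

Step 2
Reactants: 3 2,4,6-trihydroxy-3-methylbenzaldehyde
Product: 4 2,6-dihydroxy-4-methoxy-3-methylbenzaldehyde
Conditions: MeI (1.05 equiv), K2CO3 (1.0 equiv), acetone, 0 °C to rt
Reagents that add atoms: iodomethane CI
Why: Regioselective Williamson O-alkylation, since the hydroxyl para to the formyl group is the most acidic and is not hydrogen-bonded to the carbonyl, so one equivalent of MeI with a weak base should methylate it in preference to the two chelated ortho hydroxyls.

Step 3
Reactants: 4 2,6-dihydroxy-4-methoxy-3-methylbenzaldehyde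
Product: 5 2,6-bis(benzyloxy)-4-methoxy-3-methylbenzaldehyde
Conditions: BnBr (2.5 equiv), K2CO3 (3 equiv), Bu4NI (cat.), DMF, 60 °C
Reagents that add atoms: benzyl bromide BrCc1ccccc1
Why: Williamson ether synthesis under more forcing conditions benzylates the two remaining, chelated phenols.

Step 4
Reactants: 5 2,6-bis(benzyloxy)-4-methoxy-3-methylbenzaldehyde; 6 trimethyl phosphonoacetate
Product: 7 methyl (E)-3-Ar-prop-2-enoate
Conditions: NaH (1.2 equiv), THF, 0 °C to rt
Reagents that add atoms: none
Why: Horner–Wadsworth–Emmons olefination of the hindered but non-enolisable aldehyde should give the (E)-enoate, whose geometry is irrelevant because the double bond is reduced next.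

Step 5
Reactants: 7 methyl (E)-3-Ar-prop-2-enoate
Product: 8 methyl 3-Ar-propanoate
Conditions: NaBH4 (3 equiv), NiCl2·6H2O (0.2 equiv), MeOH/THF, 0 °C
Reagents that add atoms: none
Why: Nickel boride conjugate reduction saturates the enoate double bond without hydrogenolysis of the aryl benzyl ethers and without reducing the ester.

Step 6
Reactants: 8 methyl 3-Ar-propanoate (two molecules)
Product: 9 methyl 5-Ar-2-(ArCH2)-3-oxopentanoate (racemic)
Conditions: NaH (0.6 equiv), MeOH (cat.), THF, 65 °C; then AcOH, 0 °C
Reagents that add atoms: none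
Why: Claisen self-condensation, in which the ester enolate acylates a second ester molecule and deprotonation of the beta-keto ester drives the equilibrium, so that one step gives the five-carbon chain carrying one ring A unit on C2 and one on C5.

Step 7
Reactants: 9 methyl 5-Ar-2-(ArCH2)-3-oxopentanoate
Product: 10 methyl 5-Ar-2-(ArCH2)-3-(trimethylsilyloxy)pent-2-enoate
Conditions: Me3SiCl (1.5 equiv), Et3N (1.6 equiv), toluene, rt, 72 h; filtration and evaporation under argon
Reagents that add atoms: chlorotrimethylsilane C[Si](C)(C)Cl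
Why: O-silylation of the enol form of the beta-keto ester (silyl enol ether formation) gives the conjugated enol ether as the first stage of the standard two-stage preparation of 1,3-bis(silyloxy)dienes.

Step 8
Reactants: 10 methyl 5-Ar-2-(ArCH2)-3-(trimethylsilyloxy)pent-2-enoate
Product: 12 (3Z)-5-Ar-2-(ArCH2)-1-methoxy-1,3-bis(trimethylsilyloxy)penta-1,3-diene, via lithium dienolate 11 (not isolated)
Conditions: LiN(iPr)2 (1.3 equiv), THF, −78 °C; then Me3SiCl (1.5 equiv), −78 to 0 °C; evaporation, extraction into hexane, filtration under argon, used crude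
Reagents that add atoms: chlorotrimethylsilane C[Si](C)(C)Cl
Why: Kinetic gamma-deprotonation of the vinylogous ester and O-silylation of the dienolate (silyl ketene acetal formation), in which allylic 1,3-strain with the C2 substituent makes the C5 group turn toward the silyloxy side during deprotonation and should thereby give the (3Z) enol ether.

Step 9
Reactants: 13 benzyl alcohol; 14 trichloroethylene
Product: 16 (E)-benzyl 1,2-dichlorovinyl ether, via dichloroacetylene 15 (not isolated)
Conditions: KH (1.2 equiv), THF, 0 °C; then 14, −50 °C to rt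
Reagents that add atoms: none
Why: Base-induced dehydrochlorination of trichloroethylene followed by anti addition of the alkoxide to dichloroacetylene (nucleophilic addition to a haloalkyne) gives the (E)-dichlorovinyl ether.

Step 10
Reactants: 17 isovaleryl chloride
Product: 18 N-methoxy-N,3-dimethylbutanamide
Conditions: MeNHOMe·HCl (1.1 equiv), Et3N (2.2 equiv), CH2Cl2, 0 °C to rt
Reagents that add atoms: N,O-dimethylhydroxylamine hydrochloride CNOC.Cl
Why: Nucleophilic acyl substitution of the acid chloride gives the Weinreb amide.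

Step 11
Reactants: 16 (E)-benzyl 1,2-dichlorovinyl ether; 18 N-methoxy-N,3-dimethylbutanamide
Product: 21 1-(benzyloxy)-5-methylhex-1-yn-3-one, via benzyl chloroethynyl ether 19 (not isolated), via lithium benzyloxyacetylide 20 (not isolated)
Conditions: n-BuLi (2.2 equiv), THF, −78 to −40 °C; then 18 (0.9 equiv), −78 to −20 °C; cold aq. NH4Cl; kept below 0 °C and used at once
Reagents that add atoms: none
Why: Elimination of HCl and chlorine–lithium exchange give the lithium alkoxyacetylide, and its acylation stops at the chelated tetrahedral adduct (Weinreb ketone synthesis), so the ynone is released only on cold work-up.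

Step 12
Reactants: 12 (3Z)-5-Ar-2-(ArCH2)-1-methoxy-1,3-bis(trimethylsilyloxy)penta-1,3-diene; 21 1-(benzyloxy)-5-methylhex-1-yn-3-one (1.2 equiv)
Product: 24 1-[2-(benzyloxy)-3,5-bis(ArCH2)-4,6-dihydroxyphenyl]-3-methylbutan-1-one, via cycloadduct 22 (not isolated), via bis(trimethylsilyl) ether 23 (not isolated)
Conditions: Me3SiOTf (0.2 equiv), CH2Cl2, −78 to −20 °C; then 1 M HCl, THF, 0 °C
Reagents that add atoms: none
Why: Proposed new method: Me3SiOTf should silylate the ynone carbonyl to a benzyloxy-stabilised allenyl cation that is attacked at its benzyloxy-bearing carbon (beta to the ketone) by C4 of diene 12, the vinylogous and most nucleophilic terminus, after which the central carbon of the resulting silyloxyallene (the carbon alpha to the ketone) should add to the dioxocarbenium carbon C1 left from the ketene acetal; this stepwise ionic [4+2] is the Lewis acid variant of the closest known reaction type, the Diels–Alder or Mukaiyama–Michael/Claisen cycloaromatisation of 1-methoxy-1,3-bis(trimethylsilyloxy)dienes with alkynones, which has not been shown for a 2,4-disubstituted diene or a 3-alkoxy ynone. Ring B closes as a six-membered carbocycle from C1–C4 of the diene and the two alkyne carbons, the second bond by a 6-exo-trig (enolexo) attack on C1. Cycloadduct 22 should lose methanol across C1 and C4 to give arene 23, and the acidic work-up removes both silyl groups, so that the acyl group ends between a free hydroxyl and the benzyloxy group. No stereocentre is created in 24, since the two sp3 ring carbons of 22 become aromatic. The step needs regioselectivity (C4 to the beta carbon, C1 to the alpha carbon) and [4+2] instead of [3+3] ring formation: the first follows from pairing the strongest donor terminus with the oxygen-stabilised acceptor terminus and is helped by the (3Z) geometry, which turns the C4 benzyl substituent outward in the s-cis diene, and the second from the C2 substituent, which prevents aromatisation after an aldol attack of C2 on the ketone. Working at or below −20 °C keeps the benzyl ynol ether from sigmatropic rearrangement and the benzyl ethers of the terminal rings from Lewis acid cleavage.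

Step 13
Reactants: 24 1-[2-(benzyloxy)-3,5-bis(ArCH2)-4,6-dihydroxyphenyl]-3-methylbutan-1-one
Product: 25 1-[2,4-diacetoxy-6-(benzyloxy)-3,5-bis(ArCH2)phenyl]-3-methylbutan-1-one
Conditions: Ac2O (4 equiv), pyridine, DMAP (cat.), CH2Cl2, rt
Reagents that add atoms: acetic anhydride CC(=O)OC(C)=O
Why: DMAP-catalysed O-acylation converts both ring B phenols into acetates, which makes ring B electron-poor and should shield the diarylmethane bridges from acid-induced cleavage in the next step.

Step 14
Reactants: 25 1-[2,4-diacetoxy-6-(benzyloxy)-3,5-bis(ArCH2)phenyl]-3-methylbutan-1-one; 26 isovaleric acid (6 equiv)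
Product: 28 1-[2,4-diacetoxy-6-(benzyloxy)-3,5-bis(Ar'CH2)phenyl]-3-methylbutan-1-one, via mixed anhydride 27 (not isolated)
Conditions: (CF3CO)2O (6 equiv), CH2Cl2, 0 °C to rt
Reagents that add atoms: none
Why: Friedel–Crafts acylation by the mixed trifluoroacetic anhydride at the only unsubstituted carbon of each trialkoxyarene ring, which is activated by an ortho methoxy, an ortho benzyloxy and a para benzyloxy group, while ring B is fully substituted and deactivated.

Step 15
Reactants: 28 1-[2,4-diacetoxy-6-(benzyloxy)-3,5-bis(Ar'CH2)phenyl]-3-methylbutan-1-one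
Product: 29 1-[2-(benzyloxy)-3,5-bis(Ar'CH2)-4,6-dihydroxyphenyl]-3-methylbutan-1-one
Conditions: K2CO3 (cat.), MeOH/THF, rt
Reagents that add atoms: none
Why: Base-catalysed transesterification cleaves the aryl acetates (and any phenolic ester formed by stray debenzylation in step 14) while ketones and aryl ethers are inert.

Step 16
Reactants: 29 1-[2-(benzyloxy)-3,5-bis(Ar'CH2)-4,6-dihydroxyphenyl]-3-methylbutan-1-one
Product: 30 1-[3,5-bis({2,6-dihydroxy-4-methoxy-3-methyl-5-(3-methylbutanoyl)phenyl}methyl)-2,4,6-trihydroxyphenyl]-3-methylbutan-1-one (target)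
Conditions: H2 (1 atm), Pd/C, EtOAc/MeOH, rt
Reagents that add atoms: none
Why: Catalytic hydrogenolysis of the five aryl benzyl ethers under neutral conditions frees all phenols, and the hydrogen-bonded, hindered aryl ketones and the diarylmethane bridges should not be reduced at ambient pressure.

**Compound list**

1 | 2,4,6-trihydroxytoluene | Cc1c(O)cc(O)cc1O | starting material
2 | N-[(2,4,6-trihydroxy-3-methylphenyl)methylidene]-N-methylmethanaminium chloride | C[N+](C)=Cc1c(O)cc(O)c(C)c1O.[Cl-] | intermediate
3 | 2,4,6-trihydroxy-3-methylbenzaldehyde | Cc1c(O)cc(O)c(C=O)c1O | intermediate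
4 | 2,6-dihydroxy-4-methoxy-3-methylbenzaldehyde | COc1cc(O)c(C=O)c(O)c1C | intermediate
5 | 2,6-bis(benzyloxy)-4-methoxy-3-methylbenzaldehyde | COc1cc(OCc2ccccc2)c(C=O)c(OCc2ccccc2)c1C | intermediate
6 | trimethyl phosphonoacetate | COC(=O)CP(=O)(OC)OC | starting material
7 | methyl (E)-3-[2,6-bis(benzyloxy)-4-methoxy-3-methylphenyl]prop-2-enoate | COC(=O)/C=C/c1c(OCc2ccccc2)cc(OC)c(C)c1OCc1ccccc1 | intermediate
8 | methyl 3-[2,6-bis(benzyloxy)-4-methoxy-3-methylphenyl]propanoate | COC(=O)CCc1c(OCc2ccccc2)cc(OC)c(C)c1OCc1ccccc1 | intermediate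
9 | methyl 5-Ar-2-(ArCH2)-3-oxopentanoate, racemic | COC(=O)C(Cc1c(OCc2ccccc2)cc(OC)c(C)c1OCc1ccccc1)C(=O)CCc1c(OCc2ccccc2)cc(OC)c(C)c1OCc1ccccc1 | intermediate
10 | methyl 5-Ar-2-(ArCH2)-3-(trimethylsilyloxy)pent-2-enoate, double-bond geometry not controlled | COC(=O)C(Cc1c(OCc2ccccc2)cc(OC)c(C)c1OCc1ccccc1)=C(O[Si](C)(C)C)CCc1c(OCc2ccccc2)cc(OC)c(C)c1OCc1ccccc1 | intermediate
11 | lithium (3Z)-5-Ar-2-(ArCH2)-1-methoxy-3-(trimethylsilyloxy)penta-1,3-dien-1-olate | COC(O[Li])=C(Cc1c(OCc2ccccc2)cc(OC)c(C)c1OCc1ccccc1)/C(O[Si](C)(C)C)=C/Cc1c(OCc2ccccc2)cc(OC)c(C)c1OCc1ccccc1 | intermediate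
12 | (3Z)-5-Ar-2-(ArCH2)-1-methoxy-1,3-bis(trimethylsilyloxy)penta-1,3-diene, C1=C2 geometry not controlled | COC(O[Si](C)(C)C)=C(Cc1c(OCc2ccccc2)cc(OC)c(C)c1OCc1ccccc1)/C(O[Si](C)(C)C)=C/Cc1c(OCc2ccccc2)cc(OC)c(C)c1OCc1ccccc1 | intermediate
13 | benzyl alcohol | OCc1ccccc1 | starting material
14 | trichloroethylene | ClC=C(Cl)Cl | starting material
15 | dichloroacetylene | ClC#CCl | intermediate
16 | (E)-benzyl 1,2-dichlorovinyl ether | Cl/C(OCc1ccccc1)=C/Cl | intermediate
17 | isovaleryl chloride | CC(C)CC(Cl)=O | starting material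
18 | N-methoxy-N,3-dimethylbutanamide | CC(C)CC(=O)N(C)OC | intermediate
19 | benzyl chloroethynyl ether | ClC#COCc1ccccc1 | intermediate
20 | lithium benzyloxyacetylide | [Li]C#COCc1ccccc1 | intermediate
21 | 1-(benzyloxy)-5-methylhex-1-yn-3-one | CC(C)CC(=O)C#COCc1ccccc1 | intermediate
22 | 1-[2-(benzyloxy)-3,5-bis(ArCH2)-6-methoxy-4,6-bis(trimethylsilyloxy)cyclohexa-1,4-dien-1-yl]-3-methylbutan-1-one, diastereomer mixture at C3 and C6 | COC1(O[Si](C)(C)C)C(Cc2c(OCc3ccccc3)cc(OC)c(C)c2OCc2ccccc2)=C(O[Si](C)(C)C)C(Cc2c(OCc3ccccc3)cc(OC)c(C)c2OCc2ccccc2)C(OCc2ccccc2)=C1C(=O)CC(C)C | intermediate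
23 | 1-[2-(benzyloxy)-3,5-bis(ArCH2)-4,6-bis(trimethylsilyloxy)phenyl]-3-methylbutan-1-one | COc1cc(OCc2ccccc2)c(Cc2c(O[Si](C)(C)C)c(Cc3c(OCc4ccccc4)cc(OC)c(C)c3OCc3ccccc3)c(OCc3ccccc3)c(C(=O)CC(C)C)c2O[Si](C)(C)C)c(OCc2ccccc2)c1C | intermediate
24 | 1-[2-(benzyloxy)-3,5-bis(ArCH2)-4,6-dihydroxyphenyl]-3-methylbutan-1-one | COc1cc(OCc2ccccc2)c(Cc2c(O)c(Cc3c(OCc4ccccc4)cc(OC)c(C)c3OCc3ccccc3)c(OCc3ccccc3)c(C(=O)CC(C)C)c2O)c(OCc2ccccc2)c1C | intermediate
25 | 1-[2,4-diacetoxy-6-(benzyloxy)-3,5-bis(ArCH2)phenyl]-3-methylbutan-1-one | COc1cc(OCc2ccccc2)c(Cc2c(OC(C)=O)c(Cc3c(OCc4ccccc4)cc(OC)c(C)c3OCc3ccccc3)c(OCc3ccccc3)c(C(=O)CC(C)C)c2OC(C)=O)c(OCc2ccccc2)c1C | intermediate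
26 | isovaleric acid | CC(C)CC(=O)O | starting material
27 | 3-methylbutanoic trifluoroacetic anhydride | CC(C)CC(=O)OC(=O)C(F)(F)F | intermediate
28 | 1-[2,4-diacetoxy-6-(benzyloxy)-3,5-bis(Ar'CH2)phenyl]-3-methylbutan-1-one | COc1c(C(=O)CC(C)C)c(OCc2ccccc2)c(Cc2c(OC(C)=O)c(Cc3c(OCc4ccccc4)c(C(=O)CC(C)C)c(OC)c(C)c3OCc3ccccc3)c(OCc3ccccc3)c(C(=O)CC(C)C)c2OC(C)=O)c(OCc2ccccc2)c1C | intermediate
29 | 1-[2-(benzyloxy)-3,5-bis(Ar'CH2)-4,6-dihydroxyphenyl]-3-methylbutan-1-one | COc1c(C(=O)CC(C)C)c(OCc2ccccc2)c(Cc2c(O)c(Cc3c(OCc4ccccc4)c(C(=O)CC(C)C)c(OC)c(C)c3OCc3ccccc3)c(OCc3ccccc3)c(C(=O)CC(C)C)c2O)c(OCc2ccccc2)c1C | intermediate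
30 | 1-[3,5-bis({2,6-dihydroxy-4-methoxy-3-methyl-5-(3-methylbutanoyl)phenyl}methyl)-2,4,6-trihydroxyphenyl]-3-methylbutan-1-one | COc1c(C)c(O)c(Cc2c(O)c(Cc3c(O)c(C)c(OC)c(C(=O)CC(C)C)c3O)c(O)c(C(=O)CC(C)C)c2O)c(O)c1C(=O)CC(C)C | target

**Step count**

Total: 16 steps. Longest linear sequence: 13 steps (steps 1–8 and 12–16); the ynone branch (steps 9–11) joins at step 12.

**Steps most likely to fail**

Step 12. The donor-substituted ynone may be too weak an acceptor, the Michael adduct may fail to close onto C1, or the benzyl ynol ether may ionise or rearrange before it is captured. The fallback gives up the de novo construction of ring B and forms the two bridge bonds on a preformed ring B by Friedel–Crafts benzylation; it sets out from 5 and 17 and returns at 24. Aldehyde 5 would be reduced (NaBH4, MeOH/THF, 0 °C) to [2,6-bis(benzyloxy)-4-methoxy-3-methylphenyl]methanol F1. Phloroglucinol would be C-acylated with 17 (AlCl3, CH2Cl2/MeNO2) to 3-methyl-1-(2,4,6-trihydroxyphenyl)butan-1-one F2. The two hydroxyls not engaged in the chelate would be protected (MOMCl, iPr2NEt, CH2Cl2) to give 1-[2-hydroxy-4,6-bis(methoxymethoxy)phenyl]-3-methylbutan-1-one F3, and the remaining phenol benzylated (BnBr, K2CO3, DMF) to give 1-[2-(benzyloxy)-4,6-bis(methoxymethoxy)phenyl]-3-methylbutan-1-one F4. Acidic methanolysis (HCl, MeOH) would then free 1-[2-(benzyloxy)-4,6-dihydroxyphenyl]-3-methylbutan-1-one F5. Acid-catalysed double Friedel–Crafts benzylation of F5 at its two free ring carbons with two equivalents of F1 (Sc(OTf)3 cat., MeCN, 0 °C, slow addition of F1) should give 24.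

Step 14. The acidic medium may cleave or scramble the diarylmethane bridges, strip benzyl ethers, or stop at mono-acylation because the last ring position is crowded. The fallback replaces electrophilic acylation by halogenation and cross-coupling; it sets out from 25 and returns at 28. Iodination of both terminal rings at their free carbon (N-iodosuccinimide, MeCN, rt) would give 1-[2,4-diacetoxy-6-(benzyloxy)-3,5-bis({2,6-bis(benzyloxy)-3-iodo-4-methoxy-5-methylphenyl}methyl)phenyl]-3-methylbutan-1-one F6. A twofold carbonylative Negishi coupling with iBuZnBr under CO (1 atm) and Pd(PPh3)4 (zerovalent palladium) in THF at 50 °C should then install both isovaleryl groups and give 28.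

Step 11. The tetrahedral adduct may collapse early and let the acetylide add a second time, or a sluggish acylation may force warming and so trigger sigmatropic loss of the benzyl ynol ether. The fallback reaches the ynone by carbonyl addition and oxidation instead of acylation; it sets out from 16 and returns at 21. Acetylide 20, generated from 16 as in step 11, would be added to 3-methylbutanal at −78 °C to give racemic 1-(benzyloxy)-5-methylhex-1-yn-3-ol F7, and oxidation of this propargylic alcohol with MnO2 (CH2Cl2, 0 °C) should give 21.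

**Further compounds**

F1 | step 12 | [2,6-bis(benzyloxy)-4-methoxy-3-methylphenyl]methanol | COc1cc(OCc2ccccc2)c(CO)c(OCc2ccccc2)c1C
F2 | step 12 | 3-methyl-1-(2,4,6-trihydroxyphenyl)butan-1-one | CC(C)CC(=O)c1c(O)cc(O)cc1O
F3 | step 12 | 1-[2-hydroxy-4,6-bis(methoxymethoxy)phenyl]-3-methylbutan-1-one | CC(C)CC(=O)c1c(O)cc(OCOC)cc1OCOC
F4 | step 12 | 1-[2-(benzyloxy)-4,6-bis(methoxymethoxy)phenyl]-3-methylbutan-1-one | CC(C)CC(=O)c1c(OCc2ccccc2)cc(OCOC)cc1OCOC
F5 | step 12 | 1-[2-(benzyloxy)-4,6-dihydroxyphenyl]-3-methylbutan-1-one | CC(C)CC(=O)c1c(OCc2ccccc2)cc(O)cc1O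
F6 | step 14 | 1-[2,4-diacetoxy-6-(benzyloxy)-3,5-bis({2,6-bis(benzyloxy)-3-iodo-4-methoxy-5-methylphenyl}methyl)phenyl]-3-methylbutan-1-one | COc1c(I)c(OCc2ccccc2)c(Cc2c(OC(C)=O)c(Cc3c(OCc4ccccc4)c(I)c(OC)c(C)c3OCc3ccccc3)c(OCc3ccccc3)c(C(=O)CC(C)C)c2OC(C)=O)c(OCc2ccccc2)c1C
F7 | step 11 | 1-(benzyloxy)-5-methylhex-1-yn-3-ol, racemic | CC(C)CC(O)C#COCc1ccccc1
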